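The readings are simulated with made-up constants.

Two constants can be drawn from this flask, one for J forming from E and one for J returning to E. The early shares use the first, the late share their quotient.

all flasks: G 0.50 M; Q 0.49 mM

| run | remark | time |
|---|---|---|
| spring | the very flask that is asked about, followed so far |  |
| flask |  | 8.0 d |

spring run (percent of the G charged)

| time / d | E / % | J / % |
|---|---|---|
| 0.250 | 17.9 | 2.0 |
| 0.833 | 33.8 | 15.5 |
| 1.67 | 32.1 | 34.1 |
| 2.50 | 28.2 | 45.5 |
| 3.00 | 25.9 | 49.5 |

(standard deviation of a reading: 0.5 percentage points)

- what was read earlier has a scatter of 0.5 percentage points, one standard deviation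

1. share of E in E plus J at 20 min
2. share of E in E plus J at 8.0 h
3. share of E in E plus J at 8.0 d

Divide the gain of J per day by the mean E of an interval, and hold it against cJ/cE there: time drops out, and a line is expected if J forms from E and returns to it. From 0.833 d to 1.67 d you get 0.674 d⁻¹ at a ratio of 0.753. From 2.50 d to 3.00 d you get 0.296 d⁻¹ at 1.76. The line has slope 0.377 d⁻¹ and intercept 0.958 d⁻¹.

Where it reaches zero, J stops gaining; the late share is 1/(1+K), with K that end ratio, the equilibrium constant if J does return to E.

Which readings must be good? Raise the last J by one scatter and the share becomes 26.7%. Raise the last E instead and it becomes 28.6%. The approach half-life as read, ln(2)/(sum of both constants), 0.519 d, is shorter than 8.0 d.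

As read, the end ratio K is 2.54, so the share is 28.3%. Early, if E grows about in step with time, cJ/cE is about the intercept times t/2, which gives a share of 99.3% at 20 min and 86.2% at 8.0 h.

The forecast said 99.3%, 86% and 24%, adding: “The uncertainty is whether the catalyst really dies”.

The flask gives 99.4%, 85.4% and 26.6%.

    G + Q ⇌ E + Q, rate k1*[G]*[Q] forward; the back reaction follows from the equilibrium constant (K = 1.90, k = 84.0 M⁻¹ h⁻¹)
    Q + E → Q + X (k = 4.10 M⁻¹ h⁻¹)
    E ⇌ J (K = 2.70, k = 0.0390 h⁻¹)

At 8.0 d the flask's cJ/cE is 2.76, against your 2.54. The relaxation half-life of E and J by E ⇌ J alone, both ways together, is 0.540 d, short against that time. Carried to the neighbour flask with 0.0012 M of Q, your K gives a share of 28.3% again; computed, that flask stands at 25.5%.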